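Assumption: germacrane numbering is used in the explanations (ring C1–C10, lactone O–C6/C7/C11/C12, exo-methylene C13, ester carbon C14, methyl C15), and divinylzinc is used as a pre-made stock solution.

## Retrosynthetic overview

1. Target ⇐ 8α-hydroxy macrocycle 18 + silyl-protected 2-(hydroxymethyl)acrylic acid 21, joined by a Mitsunobu esterification that inverts C8 to the 8β-ester.
2. 18 ⇐ seco-aldehyde 17 by closing C7–C8: Cr(II) reduces the 3-(bromomethyl)butenolide so that its β-carbon C7, normally an acceptor position, attacks the α-acetoxy aldehyde C8. This one step makes the ten-membered ring, C7, C8 and the exo-methylene lactone.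
3. 17 ⇐ enal 11: C6 by catalytic asymmetric vinylzinc addition, butenolide by acylation with 2-(bromomethyl)acrylic acid and RCM, aldehyde C8 by glycol cleavage of the acetonide.
4. 11 ⇐ (Z)-α-iodoenoate 7 + (R)-glyceraldehyde acetonide 8 by Ni/Cr coupling (C9–C10 bond, C9 under Felkin control); 7 ⇐ geranyl acetate 1 by ozonolysis and iodo-Wittig olefination.
5. Ring order: butenolide first (RCM), carbocycle last (Cr allylation).

## Route

Step 1
Reactants: 1 geranyl acetate, (2E)-3,7-dimethylocta-2,6-dien-1-yl acetate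
Product: 3 (2E)-3-methyl-6-oxohex-2-en-1-yl acetate, via ozonide 2 (not isolated)
Conditions: O3 (1.0 equiv), CH2Cl2, −78 °C; then Me2S, −78 °C → rt
Reagents that add atoms: ozone, [O-][O+]=O
Why: Chemoselective ozonolysis (Criegee) of the electron-rich 6,7-olefin; the 2,3-olefin is deactivated by the allylic acetate and keeps its E geometry.

Step 2
Reactants: 3 (2E)-3-methyl-6-oxohex-2-en-1-yl acetate; 4 methyl (triphenyl-λ5-phosphanylidene)acetate
Product: 7 methyl (2Z,6E)-8-hydroxy-2-iodo-6-methylocta-2,6-dienoate, via iodo ylide 5 (not isolated), via acetoxy iodoenoate 6 (not isolated)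
Conditions: 4, NIS, CH2Cl2, −20 °C; then 3, −20 °C → rt; then MeOH, K2CO3 (0.3 equiv), 0 °C
Reagents that add atoms: N-iodosuccinimide, O=C1CCC(=O)N1I
Why: Wittig olefination with the α-iodo ylide made in situ puts the chain trans to the ester (Z-iodoalkene, the C1=C10 geometry of the target), and catalytic methanolysis in the same flask frees the allylic alcohol (the methyl ester is degenerate towards MeOH).

Step 3
Reactants: 7 methyl (2Z,6E)-8-hydroxy-2-iodo-6-methylocta-2,6-dienoate; 8 (4R)-2,2-dimethyl-1,3-dioxolane-4-carbaldehyde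
Product: 9 methyl (2E,6E)-2-{(S)-[(4R)-2,2-dimethyl-1,3-dioxolan-4-yl](hydroxy)methyl}-8-hydroxy-6-methylocta-2,6-dienoate
Conditions: CrCl2 (4 equiv), NiCl2 (2 mol %), DMF, rt; minor syn isomer removed by chromatography
Reagents that add atoms: none
Why: Nozaki–Hiyama–Kishi coupling: the alkenylchromium, formed with retention of olefin geometry, adds to the aldehyde on its Felkin–Anh face (anti to the dioxolane oxygen), which sets C9 (S); free hydroxyl groups are tolerated.

Step 4
Reactants: 9 (diol from step 3)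
Product: 10 methyl (2E,6E)-2-{(S)-[(4R)-2,2-dimethyl-1,3-dioxolan-4-yl](hydroxy)methyl}-6-methyl-8-oxoocta-2,6-dienoate
Conditions: TEMPO (10 mol %), PhI(OAc)2 (1.1 equiv), CH2Cl2, rt
Reagents that add atoms: none
Why: Oxoammonium (TEMPO/BAIB) oxidation takes the primary allylic alcohol to the E-enal and leaves the hindered secondary alcohol at C9 alone.

Step 5
Reactants: 10 (hydroxy enal)
Product: 11 methyl (2E,6E)-2-{(S)-acetoxy[(4R)-2,2-dimethyl-1,3-dioxolan-4-yl]methyl}-6-methyl-8-oxoocta-2,6-dienoate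
Conditions: Ac2O, pyridine, DMAP (cat.), CH2Cl2, 0 °C
Reagents that add atoms: acetic anhydride, CC(=O)OC(C)=O
Why: Standard acylation installs the C9 acetate of the target while C9–OH is the only hydroxyl group present.

Step 6
Reactants: 11 (acetoxy enal)
Product: 12 methyl (2E,6E,8S)-2-{(S)-acetoxy[(4R)-2,2-dimethyl-1,3-dioxolan-4-yl]methyl}-8-hydroxy-6-methyldeca-2,6,9-trienoate
Conditions: (CH2=CH)2Zn (2 equiv), (−)-DAIB (10 mol %), toluene, −20 → 0 °C; aq NH4Cl
Reagents that add atoms: divinylzinc, C=C[Zn]C=C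
Why: Amino-alcohol-catalysed (Noyori/Oppolzer-type) 1,2-addition of divinylzinc to the Si face of the enal (reagent control, same sense as dialkylzincs with (−)-DAIB) sets C6 (S in the carbinol); organozincs leave the esters untouched.

Step 7
Reactants: 12 (divinyl carbinol); 13 2-(bromomethyl)prop-2-enoic acid
Product: 14 methyl (2E,6E,8S)-2-{(S)-acetoxy[(4R)-2,2-dimethyl-1,3-dioxolan-4-yl]methyl}-8-{[2-(bromomethyl)prop-2-enoyl]oxy}-6-methyldeca-2,6,9-trienoate
Conditions: DIC, DMAP (5 mol %), CH2Cl2, −20 → 0 °C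
Reagents that add atoms: none
Why: Steglich esterification under near-neutral conditions acylates the bis-allylic alcohol without ionising it, so C6 is retained.

Step 8
Reactants: 14 (acrylate ester)
Product: 15 methyl (2E,6E)-2-{(S)-acetoxy[(4R)-2,2-dimethyl-1,3-dioxolan-4-yl]methyl}-7-[(2R)-4-(bromomethyl)-5-oxo-2,5-dihydrofuran-2-yl]-6-methylhepta-2,6-dienoate
Conditions: Grubbs II (5 mol %), CH2Cl2 (5 mM), 40 °C
Reagents that add atoms: none
Why: Ring-closing metathesis starts at the only monosubstituted olefin and closes onto the acrylate to give the butenolide; the trisubstituted olefins and the allylic bromide are spectators.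

Step 9
Reactants: 15 (bromobutenolide acetonide)
Product: 17 methyl (2E,6E)-2-[(1S)-1-acetoxy-2-oxoethyl]-7-[(2R)-4-(bromomethyl)-5-oxo-2,5-dihydrofuran-2-yl]-6-methylhepta-2,6-dienoate, via diol 16 (not isolated)
Conditions: H5IO6 (2 equiv), EtOAc, rt; used crude at once
Reagents that add atoms: none
Why: Periodic acid hydrolyses the terminal acetonide and cleaves the diol in one pot (Malaprade glycol cleavage), giving the α-acetoxy aldehyde without base, so C9 is not epimerised.

Step 10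
Reactants: 17 (seco-aldehyde)
Product: 18 methyl (3aR,4R,5S,6E,10E,11aR)-5-acetoxy-4-hydroxy-10-methyl-3-methylidene-2-oxo-2,3,3a,4,5,8,9,11a-octahydrocyclodeca[b]furan-6-carboxylate (8α-OH, 9α-OAc, trans-fused 6,12-lactone)
Conditions: CrCl2 (8 equiv), THF/DMF (10:1), rt, 17 added by syringe pump over 12 h (final 2 mM)
Reagents that add atoms: none
Why: Intramolecular Nozaki–Hiyama (Cr-Barbier) allylation: Cr(II) turns the allylic bromide into an allylchromium(III) whose γ-carbon C7 (the β-carbon of the butenolide, normally its electrophilic position) adds to the tethered aldehyde C8 with allylic transposition, unveiling the exo-methylene lactone; attack anti to the C6 side chain gives the trans-fused lactone (cis fusion would need a near-eclipsed C5–C6–C7–C8 torsion in the forming ring), and the chair Zimmerman–Traxler array with the ring-fixed E-type γ-substituent and the aldehyde chain both equatorial, which is also the Felkin–Anh face of the α-acetoxy aldehyde, is expected to give the 7,8-anti/8,9-anti alcohol (8α-OH).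

Step 11
Reactants: 19 2-(hydroxymethyl)prop-2-enoic acid
Product: 21 2-{[(tert-butyldimethylsilyl)oxy]methyl}prop-2-enoic acid, via bis-silyl derivative 20 (not isolated)
Conditions: TBSCl (2.2 equiv), imidazole, DMF, rt; then AcOH/H2O/THF, rt
Reagents that add atoms: tert-butyldimethylsilyl chloride, CC(C)(C)[Si](C)(C)Cl
Why: Silylation of both OH groups followed by selective hydrolysis of the labile silyl ester leaves the silyl-ether acid.

Step 12
Reactants: 18 (8α-hydroxy macrocycle); 21 (silyl-ether acid)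
Product: 23 target CNP0291058.1, methyl (3aS,4S,5S,6E,10E,11aR)-5-acetoxy-4-{[2-(hydroxymethyl)prop-2-enoyl]oxy}-10-methyl-3-methylidene-2-oxo-2,3,3a,4,5,8,9,11a-octahydrocyclodeca[b]furan-6-carboxylate, via silyl ether 22 (not isolated)
Conditions: PPh3, DIAD, THF, 0 °C → rt; then HF·pyridine, pyridine, 0 °C → rt
Reagents that add atoms: none
Why: Mitsunobu esterification displaces the activated 8α-oxygen by the carboxylate with SN2 inversion (C8 has no allylic system for SN2′ and the cis 9-acetate cannot participate), giving the 8β-ester of the target, and HF·pyridine then cleaves the primary allylic silyl ether without touching the acetate, the methyl ester or the Michael acceptors.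

## Compound list

1 | geranyl acetate, (2E)-3,7-dimethylocta-2,6-dien-1-yl acetate | CC(=O)OC/C=C(\C)CCC=C(C)C | starting material
2 | 3-[(3E)-5-acetoxy-3-methylpent-3-en-1-yl]-5,5-dimethyl-1,2,4-trioxolane (ozonide, both epimers at the ring CH) | CC(=O)OC/C=C(\C)CCC1OOC(C)(C)O1 | intermediate (not isolated)
3 | (2E)-3-methyl-6-oxohex-2-en-1-yl acetate | CC(=O)OC/C=C(\C)CCC=O | intermediate
4 | methyl (triphenyl-λ5-phosphanylidene)acetate | COC(=O)C=P(c1ccccc1)(c1ccccc1)c1ccccc1 | starting material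
5 | methyl iodo(triphenyl-λ5-phosphanylidene)acetate | COC(=O)C(I)=P(c1ccccc1)(c1ccccc1)c1ccccc1 | intermediate (not isolated)
6 | methyl (2Z,6E)-8-acetoxy-2-iodo-6-methylocta-2,6-dienoate | CC(=O)OC/C=C(\C)CC/C=C(\I)C(=O)OC | intermediate (not isolated)
7 | methyl (2Z,6E)-8-hydroxy-2-iodo-6-methylocta-2,6-dienoate | OC/C=C(\C)CC/C=C(\I)C(=O)OC | intermediate
8 | (4R)-2,2-dimethyl-1,3-dioxolane-4-carbaldehyde, (R)-glyceraldehyde acetonide | O=C[C@H]1COC(C)(C)O1 | starting material
9 | methyl (2E,6E)-2-{(S)-[(4R)-2,2-dimethyl-1,3-dioxolan-4-yl](hydroxy)methyl}-8-hydroxy-6-methylocta-2,6-dienoate | OC/C=C(\C)CC/C=C(/C(=O)OC)[C@H](O)[C@H]1COC(C)(C)O1 | intermediate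
10 | methyl (2E,6E)-2-{(S)-[(4R)-2,2-dimethyl-1,3-dioxolan-4-yl](hydroxy)methyl}-6-methyl-8-oxoocta-2,6-dienoate | O=C/C=C(\C)CC/C=C(/C(=O)OC)[C@H](O)[C@H]1COC(C)(C)O1 | intermediate
11 | methyl (2E,6E)-2-{(S)-acetoxy[(4R)-2,2-dimethyl-1,3-dioxolan-4-yl]methyl}-6-methyl-8-oxoocta-2,6-dienoate | O=C/C=C(\C)CC/C=C(/C(=O)OC)[C@H](OC(C)=O)[C@H]1COC(C)(C)O1 | intermediate
12 | methyl (2E,6E,8S)-2-{(S)-acetoxy[(4R)-2,2-dimethyl-1,3-dioxolan-4-yl]methyl}-8-hydroxy-6-methyldeca-2,6,9-trienoate | C=C[C@H](O)/C=C(\C)CC/C=C(/C(=O)OC)[C@H](OC(C)=O)[C@H]1COC(C)(C)O1 | intermediate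
13 | 2-(bromomethyl)prop-2-enoic acid | C=C(CBr)C(=O)O | starting material
14 | methyl (2E,6E,8S)-2-{(S)-acetoxy[(4R)-2,2-dimethyl-1,3-dioxolan-4-yl]methyl}-8-{[2-(bromomethyl)prop-2-enoyl]oxy}-6-methyldeca-2,6,9-trienoate | C=C[C@H](OC(=O)C(=C)CBr)/C=C(\C)CC/C=C(/C(=O)OC)[C@H](OC(C)=O)[C@H]1COC(C)(C)O1 | intermediate
15 | methyl (2E,6E)-2-{(S)-acetoxy[(4R)-2,2-dimethyl-1,3-dioxolan-4-yl]methyl}-7-[(2R)-4-(bromomethyl)-5-oxo-2,5-dihydrofuran-2-yl]-6-methylhepta-2,6-dienoate | O=C1O[C@H](/C=C(\C)CC/C=C(/C(=O)OC)[C@H](OC(C)=O)[C@H]2COC(C)(C)O2)C=C1CBr | intermediate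
16 | methyl (2E,6E)-2-[(1S,2R)-1-acetoxy-2,3-dihydroxypropyl]-7-[(2R)-4-(bromomethyl)-5-oxo-2,5-dihydrofuran-2-yl]-6-methylhepta-2,6-dienoate | O=C1O[C@H](/C=C(\C)CC/C=C(/C(=O)OC)[C@H](OC(C)=O)[C@H](O)CO)C=C1CBr | intermediate (not isolated)
17 | methyl (2E,6E)-2-[(1S)-1-acetoxy-2-oxoethyl]-7-[(2R)-4-(bromomethyl)-5-oxo-2,5-dihydrofuran-2-yl]-6-methylhepta-2,6-dienoate | O=C1O[C@H](/C=C(\C)CC/C=C(/C(=O)OC)[C@H](OC(C)=O)C=O)C=C1CBr | intermediate
18 | methyl (3aR,4R,5S,6E,10E,11aR)-5-acetoxy-4-hydroxy-10-methyl-3-methylidene-2-oxo-2,3,3a,4,5,8,9,11a-octahydrocyclodeca[b]furan-6-carboxylate (8α-alcohol) | O[C@@H]1[C@H]2C(=C)C(=O)O[C@@H]2/C=C(\C)CC/C=C(/C(=O)OC)[C@@H]1OC(C)=O | intermediate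
19 | 2-(hydroxymethyl)prop-2-enoic acid | C=C(CO)C(=O)O | starting material
20 | tert-butyldimethylsilyl 2-{[(tert-butyldimethylsilyl)oxy]methyl}prop-2-enoate | C=C(CO[Si](C)(C)C(C)(C)C)C(=O)O[Si](C)(C)C(C)(C)C | intermediate (not isolated)
21 | 2-{[(tert-butyldimethylsilyl)oxy]methyl}prop-2-enoic acid | C=C(CO[Si](C)(C)C(C)(C)C)C(=O)O | intermediate
22 | methyl (3aS,4S,5S,6E,10E,11aR)-5-acetoxy-4-[(2-{[(tert-butyldimethylsilyl)oxy]methyl}prop-2-enoyl)oxy]-10-methyl-3-methylidene-2-oxo-2,3,3a,4,5,8,9,11a-octahydrocyclodeca[b]furan-6-carboxylate | C=C(CO[Si](C)(C)C(C)(C)C)C(=O)O[C@H]1[C@H]2C(=C)C(=O)O[C@@H]2/C=C(\C)CC/C=C(/C(=O)OC)[C@@H]1OC(C)=O | intermediate (not isolated)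
23 | CNP0291058.1, methyl (3aS,4S,5S,6E,10E,11aR)-5-acetoxy-4-{[2-(hydroxymethyl)prop-2-enoyl]oxy}-10-methyl-3-methylidene-2-oxo-2,3,3a,4,5,8,9,11a-octahydrocyclodeca[b]furan-6-carboxylate | C=C(CO)C(=O)O[C@H]1[C@H]2C(=C)C(=O)O[C@@H]2/C=C(\C)CC/C=C(/C(=O)OC)[C@@H]1OC(C)=O | target

## Step count and risks

Total steps: 12 (11 in the main line plus step 11 for acid 21). Longest linear sequence: 11 (steps 1–10 and 12).

Most likely to fail, in order:

Step 10 (ring closure, which also decides C7 and C8). The chain may oligomerise, or the closed transition state may not give the predicted 8α-alcohol. The fallback sets out from 15. Palladium-catalysed exchange of the bromide with hexabutylditin (Pd2(dba)3, THF) gives the tributylstannylmethyl butenolide F1. Aqueous acetic acid and then NaIO4 give the stannyl diol F2 and the stannyl aldehyde F3. BF3·OEt2 in CH2Cl2 at −78 °C (1 mM) then closes the ring through an open, antiperiplanar SE2′ transition state. For γ-substituted allylstannanes this favours the 7,8-syn adduct, the 8β-alcohol F4. Steglich esterification of F4 with 21 (DIC, DMAP, retention) comes back to the route at 22, which is desilylated as in step 12. If the chromium reaction itself gives F4, the same ending applies.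

Step 12 (inversion at a hindered ring carbinol next to two Michael acceptors). The fallback sets out from 18. Tf2O and pyridine in CH2Cl2 at −40 °C give the 8α-triflate F5. This is displaced with the cesium carboxylate F6 (made from 21 and Cs2CO3; 18-crown-6, toluene, rt) in a plain SN2 reaction. It comes back to the route at 22.

Step 6 (enantiocontrol in the transfer of an unsubstituted vinyl group to a functionalised enal). The fallback sets out from 11. Vinylmagnesium bromide in THF at −78 °C gives the C6-epimeric carbinol mixture F7. Dess–Martin periodinane gives the cross-conjugated dienone F8. (R)-Me-CBS with catecholborane in toluene at −78 °C reduces F8 and comes back to the route at 12.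

## Further compounds

F1 | step 10 | methyl (2E,6E)-2-{(S)-acetoxy[(4R)-2,2-dimethyl-1,3-dioxolan-4-yl]methyl}-6-methyl-7-{(2R)-5-oxo-4-[(tributylstannyl)methyl]-2,5-dihydrofuran-2-yl}hepta-2,6-dienoate | O=C1O[C@H](/C=C(\C)CC/C=C(/C(=O)OC)[C@H](OC(C)=O)[C@H]2COC(C)(C)O2)C=C1C[Sn](CCCC)(CCCC)CCCC
F2 | step 10 | methyl (2E,6E)-2-[(1S,2R)-1-acetoxy-2,3-dihydroxypropyl]-6-methyl-7-{(2R)-5-oxo-4-[(tributylstannyl)methyl]-2,5-dihydrofuran-2-yl}hepta-2,6-dienoate | O=C1O[C@H](/C=C(\C)CC/C=C(/C(=O)OC)[C@H](OC(C)=O)[C@H](O)CO)C=C1C[Sn](CCCC)(CCCC)CCCC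
F3 | step 10 | methyl (2E,6E)-2-[(1S)-1-acetoxy-2-oxoethyl]-6-methyl-7-{(2R)-5-oxo-4-[(tributylstannyl)methyl]-2,5-dihydrofuran-2-yl}hepta-2,6-dienoate | O=C1O[C@H](/C=C(\C)CC/C=C(/C(=O)OC)[C@H](OC(C)=O)C=O)C=C1C[Sn](CCCC)(CCCC)CCCC
F4 | step 10 | methyl (3aR,4S,5S,6E,10E,11aR)-5-acetoxy-4-hydroxy-10-methyl-3-methylidene-2-oxo-2,3,3a,4,5,8,9,11a-octahydrocyclodeca[b]furan-6-carboxylate (8β-alcohol, C8 epimer of 18) | O[C@H]1[C@H]2C(=C)C(=O)O[C@@H]2/C=C(\C)CC/C=C(/C(=O)OC)[C@@H]1OC(C)=O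
F5 | step 12 | methyl (3aS,4R,5S,6E,10E,11aR)-5-acetoxy-10-methyl-3-methylidene-2-oxo-4-{[(trifluoromethyl)sulfonyl]oxy}-2,3,3a,4,5,8,9,11a-octahydrocyclodeca[b]furan-6-carboxylate | FC(F)(F)S(=O)(=O)O[C@@H]1[C@H]2C(=C)C(=O)O[C@@H]2/C=C(\C)CC/C=C(/C(=O)OC)[C@@H]1OC(C)=O
F6 | step 12 | cesium 2-{[(tert-butyldimethylsilyl)oxy]methyl}prop-2-enoate | C=C(CO[Si](C)(C)C(C)(C)C)C(=O)[O-].[Cs+]
F7 | step 6 | methyl (2E,6E)-2-{(S)-acetoxy[(4R)-2,2-dimethyl-1,3-dioxolan-4-yl]methyl}-8-hydroxy-6-methyldeca-2,6,9-trienoate (both C8 epimers) | C=CC(O)/C=C(\C)CC/C=C(/C(=O)OC)[C@H](OC(C)=O)[C@H]1COC(C)(C)O1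
F8 | step 6 | methyl (2E,6E)-2-{(S)-acetoxy[(4R)-2,2-dimethyl-1,3-dioxolan-4-yl]methyl}-6-methyl-8-oxodeca-2,6,9-trienoate | C=CC(=O)/C=C(\C)CC/C=C(/C(=O)OC)[C@H](OC(C)=O)[C@H]1COC(C)(C)O1
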